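The readings were computed with constants of no real substance; the scatter is artificial.

Start from the leftover: at 10.0 h the amber run holds 5.2% of its charge as target, so 94.8% of the charge lies elsewhere, and you may ask whether the size of the charge matters at all.

common to all: gas phase 180 mM (held)
- amber: solid substrate 0.56 M; run made earlier
- blue: solid substrate 0.88 M; run made earlier
- flask: solid substrate 0.40 M; time 8.0 h

- amber (time / h: target / %): 2.00: 0.9; 4.00: 1.8; 6.00: 3.1; 8.00: 4.6; 10.0: 5.2
- blue (time / h: target / %): 0.833: 0; 1.33: 0; 2.50: 0.2; 5.00: 1.4; 10.0: 3.2

(readings scatter by 0.3 percentage points)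

- target at 8.0 h, in percent of the solid substrate charged
- concentration of dissolved gas in solution at 8.0 h, in percent of saturation

First, does more solid give more target? Turn percentages into concentrations. At 10.0 h, amber holds 29.1 mM and blue 28.2 mM, though blue was charged 1.57 times as heavily. So [target] looks zero order in the charge, and the percentage should go as one over the charge.

Second, can you carry a slope? Amber makes 2.52 mM h⁻¹ over its first 4.00 h, then 3.92 mM h⁻¹, which is faster. The rate drifts, so carry a reading at the asked time instead: amber at 8.00 h gives 25.8 mM, the charge-free [target].

Third, is the flask's charge enough? Its 0.40 M is 15.5 times that concentration, so you divide and reckon 6.44%, a figure carrying amber's scatter.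

The forecast says 6% of target, lower than your figure, and 92% of saturation, with a roughly zero-order rate “as expected if the solution stays saturated with substrate”.

The flask gives 6.00% of target, with dissolved gas at 62.2% of saturation.

    gas phase ⇌ dissolved gas, rate k1*(csat - [dissolved gas]) (kL = 7.40 × 10⁻⁵ s⁻¹)
    starting material + dissolved gas → target (k = 3.30 × 10⁻⁴ M⁻¹ s⁻¹)
    starting material → side product (k = 3.10 × 10⁻⁵ s⁻¹)
    dissolved gas ⇌ dormant form (K = 2.70, k = 2.10 × 10⁻⁵ s⁻¹)
    dissolved gas + target → over-reaction product (k = 3.60 × 10⁻⁴ M⁻¹ s⁻¹)
    solid substrate ⇌ starting material, rate k6*(cs6 - [starting material]) while solid is left; crystals form when [starting material] > cs6 (solubility = 0.150 M, k = 3.70 × 10⁻⁵ s⁻¹)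

That target is 24.0 mM, against the 25.8 mM you carried. The rate of dissolving contains no amount of solid while solid is left, and 70.1% of this flask's charge is still solid at 8.00 h. With the low solubility of starting material lifted, target in this flask goes from 6.00% to 19.0%, a shift of 13 percentage points. For the neighbour flask charged with 0.16 M, 25.8 mM gives 16.1%; the computed neighbour gives 15.0%.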